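- The target is the middle stage of two stages in series: by the proposed steps, starting material and reagent make it over the catalyst, and free catalyst then turns it into over-reaction product, a pseudo-first-order loss proportional to c(free catalyst). What we need for the noon, winter and dawn flasks is how far this second stage has caught up with the first.

common to all: starting material 0.40 M
- Sunday's: second substrate 0.20 M; reagent 0.80 M; protic impurity 0.040 M; free catalyst 0.30 mM; temperature 20 °C; run made earlier
- noon: second substrate 0.200 M; reagent 0.800 M; protic impurity 0.0400 M; free catalyst 0.20 mM; temperature 20 °C; time 50 min
- winter: second substrate 0.200 M; reagent 0.800 M; protic impurity 0.0400 M; free catalyst 0.20 mM; temperature 28 °C; time 50 min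
- dawn: second substrate 0.200 M; reagent 0.800 M; protic impurity 0.0400 M; free catalyst 0.20 mM; temperature 36 °C; time 50 min

Sunday's run (percent of the starting material charged)

| time / min | target / % | starting material / % |
|---|---|---|
| 2.00 | 2.3 | 98.3 |
| 5.00 | 4.0 | 96.1 |
| 10.0 | 7.6 | 92.1 |
| 15.0 | 11.3 | 87.4 |

(standard deviation of a reading: 1 percentage point)

- steps that have been proposed: reagent + catalyst intermediate A -> free catalyst + target; free catalyst + target -> free catalyst + over-reaction product; second substrate + free catalyst <-> catalyst intermediate B; second substrate + protic impurity -> quenched substrate; reagent + catalyst intermediate B -> free catalyst + second product; starting material + free catalyst <-> catalyst intermediate A; catalyst intermediate B + target -> spent catalyst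
- the earlier runs do not show what temperature does; that part of a forecast is a guess
- no earlier run changes the charge of free catalyst; that part of a forecast is a guess

- which of the two there is more of at the end, noon (target / over-reaction product)
- which of the two there is more of at the end, winter (target / over-reaction product)
- which of the two there is more of at the end, dawn (target / over-reaction product)
- how much target is there at the end, in percent of the starting material charged: noon
- how much target is there at the end, in percent of the starting material charged: winter
- how much target is there at the end, in percent of the starting material charged: dawn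

- At the last reading of Sunday's run, the starting material lost exceeds the target by 1.3 percentage points, which we book as over-reaction product, so there is 0.115 of it per target; with a scatter of 1 point on each reading, this is a rough number.
- If target grows steadily, over-reaction product grows with the square of time, so their ratio grows with c(free catalyst) times time, and scaling Sunday's value to noon gives 0.256: this is the split ratio ρ, over-reaction product per target, whose neutral point is the even split at 1.
- For noon, ρ is less than 1, so we expect target to lead there.
- One number gives the split but not the amount, so we add the loss of starting material, scaled the same way to 28.0 %, which gives 22.3 % target at noon.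
- Temperature is a guess in our reckoning: we let every rate multiply by 1.41 from noon to winter and again from winter to dawn, which gives 29.1 % target in winter and 37.0 % at dawn, with ρ at dawn 0.511, still less than 1, though it rests on the same rough reading and on that guess.
- The forecast names target as the larger in each flask, with 23 %, 34 % and 40 % of it, and expects that over-reaction “grows at dawn and flattens the yield”.
- The flasks give 20.8 %, 26.5 % and 29.9 % target against 3.47 %, 7.83 % and 16.0 % over-reaction product, so target leads in each, and ρ stands at 0.167 at noon, against our 0.256, and at 0.537 at dawn, against our 0.511.

    reagent + catalyst intermediate A → free catalyst + target (k = 0.688 M⁻¹ s⁻¹, Ea = 43.0 kJ mol⁻¹)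
    free catalyst + target → free catalyst + over-reaction product (k = 0.841 M⁻¹ s⁻¹, Ea = 41.0 kJ mol⁻¹)
    second substrate + free catalyst ⇌ catalyst intermediate B (K = 1.65 M⁻¹, k = 2.70 M⁻¹ s⁻¹, Ea = 58.0 kJ mol⁻¹, ΔH = −4.00 kJ mol⁻¹)
    second substrate + protic impurity → quenched substrate (k = 0.00122 M⁻¹ s⁻¹, Ea = 49.0 kJ mol⁻¹)
    reagent + catalyst intermediate B → free catalyst + second product (k = 1.39 M⁻¹ s⁻¹, Ea = 48.0 kJ mol⁻¹)
    starting material + free catalyst ⇌ catalyst intermediate A (K = 1.70 M⁻¹, k = 18.3 M⁻¹ s⁻¹, Ea = 36.0 kJ mol⁻¹, ΔH = −4.00 kJ mol⁻¹)
    catalyst intermediate B + target → spent catalyst (k = 6.00 × 10⁻⁵ M⁻¹ s⁻¹, Ea = 71.0 kJ mol⁻¹)
    (constants at 20 °C)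

- The neighbouring flask repeats winter with 8.0 × 10⁻⁵ M of free catalyst, so we scale winter's ρ of 0.295 in proportion to the catalyst charge and expect 0.118; that flask holds 14.7 % target and 1.45 % over-reaction product, a ρ of 0.0986.

Readings and results were computed with constants of no real substance; the scatter is artificial.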